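**Plan**

1. Retrosynthesis: the six aryl acetates come off last. Before that, the cyclohexene is cut in one retro-[4+2] at two ring bonds, CH2–CH(2,4-dihydroxyphenyl) and CH(acyl)–CH(benzofuran-5-yl). This gives an (E)-2'-hydroxychalcone (morachalcone A triacetate) and an (E)-1-aryl-3-methylbuta-1,3-diene (a dehydroprenyl 2-arylbenzofuran triacetate).
2. Enabling feature: the ring C=C lies between the methyl-bearing carbon and the CH next to the benzofuranyl-bearing carbon, i.e. 3,4 to the acyl-bearing carbon (4-acylcyclohexene retron). The acyl group is an ortho-hydroxyaryl ketone whose phenol O and C=O can clamp boron in a six-membered O–B–O=C chelate, a temporary ring that activates the enone and carries the chiral ligand.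
3. Chalcone arm (steps 1–8): an aromatic Claisen rearrangement puts the prenyl group on C-3 of 2,4-dihydroxyacetophenone; Claisen–Schmidt condensation follows; MOM groups are then exchanged for acetates, leaving the chelated 2'-OH free.
4. Diene arm (steps 9–14): the furan ring is closed first (Sonogashira coupling/5-endo-dig cyclisation on 4-bromo-6-iodoresorcinol); the diene is then attached at the bromide by Suzuki coupling.
5. Ring order: furan ring (step 10), cyclohexene ring (step 15), global deacetylation (step 16).
6. Stereochemistry: all three stereocentres arise in step 15. Acyl/aryl trans comes from the E-enone, benzofuranyl/acyl trans from the exo mode, and the absolute sense from the (S)-VANOL borate. The all-equatorial product is the stable epimer at the α-keto carbon, so it should hold through the basic last step.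

Key step: step 15

Assumption: the sense of facial induction of the VANOL borate on the chelated enone is taken, by analogy with related 2'-hydroxychalcone cycloadditions, to be (S)-ligand → (1R,2R,6S) adduct. Should the first trial show the opposite sense, (R)-VANOL is used with no other change.

**Route**

Step 1
Reactants: 1 2,4-dihydroxyacetophenone; 2 3-chloro-3-methylbut-1-yne
Product: 3 1-[2-hydroxy-4-[(2-methylbut-3-yn-2-yl)oxy]phenyl]ethan-1-one
Conditions: K2CO3, KI (cat.), CuI (cat.), acetone, reflux
Reagents that add atoms: none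
Why: Copper-assisted Williamson-type O-propargylation should occur only at the 4-OH, because the 2-OH is held in a hydrogen bond to the acetyl carbonyl and is much less nucleophilic.

Step 2
Reactants: 3 1-[2-hydroxy-4-[(2-methylbut-3-yn-2-yl)oxy]phenyl]ethan-1-one
Product: 4 1-[2-hydroxy-4-[(2-methylbut-3-en-2-yl)oxy]phenyl]ethan-1-one
Conditions: H2 (1 atm), Lindlar catalyst, quinoline, EtOAc, rt
Reagents that add atoms: none
Why: Lindlar semihydrogenation should stop at the alkene and leave the aryl ketone and the tertiary allylic C–O bond untouched.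

Step 3
Reactants: 4 1-[2-hydroxy-4-[(2-methylbut-3-en-2-yl)oxy]phenyl]ethan-1-one
Product: 5 1-[2,4-dihydroxy-3-(3-methylbut-2-en-1-yl)phenyl]ethan-1-one
Conditions: PhNEt2, 130 °C
Reagents that add atoms: none
Why: The aromatic Claisen ([3,3]) rearrangement of the 1,1-dimethylallyl ether should deliver a 3-methylbut-2-enyl group to C-3, the ortho position between the two oxygens, which is favoured by the bond fixation imposed by the chelated 2-OH/acetyl pair, and tautomerisation restores the phenol.

Step 4
Reactants: 5 1-[2,4-dihydroxy-3-(3-methylbut-2-en-1-yl)phenyl]ethan-1-one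
Product: 6 1-[2-hydroxy-4-(methoxymethoxy)-3-(3-methylbut-2-en-1-yl)phenyl]ethan-1-one
Conditions: MOMCl (1.1 equiv), K2CO3, acetone, rt
Reagents that add atoms: chloromethyl methyl ether, COCCl
Why: O-Alkylation (acetal protection) should take the free 4-OH selectively, since the 2-OH is chelated to the ketone.

Step 5
Reactants: 7 2,4-dihydroxybenzaldehyde
Product: 8 2,4-bis(methoxymethoxy)benzaldehyde
Conditions: MOMCl (2.5 equiv), K2CO3, acetone, reflux
Reagents that add atoms: chloromethyl methyl ether, COCCl
Why: Exhaustive O-alkylation under forcing conditions protects both phenols as base-stable MOM acetals, so the aldehyde stays electrophilic in the aldol step.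

Step 6
Reactants: 6 1-[2-hydroxy-4-(methoxymethoxy)-3-(3-methylbut-2-en-1-yl)phenyl]ethan-1-one; 8 2,4-bis(methoxymethoxy)benzaldehyde
Product: 9 (2E)-3-[2,4-bis(methoxymethoxy)phenyl]-1-[2-hydroxy-4-(methoxymethoxy)-3-(3-methylbut-2-en-1-yl)phenyl]prop-2-en-1-one
Conditions: KOH (aq), EtOH, rt
Reagents that add atoms: none
Why: Claisen–Schmidt condensation (aldol addition, then E1cB dehydration) should give the conjugated E-enone as the thermodynamic product, and MOM ethers and the prenyl group are inert to hydroxide.

Step 7
Reactants: 9 MOM-protected chalcone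
Product: 10 morachalcone A, (2E)-1-[2,4-dihydroxy-3-(3-methylbut-2-en-1-yl)phenyl]-3-(2,4-dihydroxyphenyl)prop-2-en-1-one
Conditions: conc. HCl (cat.), MeOH, 40 °C, stopped at full conversion
Reagents that add atoms: none
Why: Acid-catalysed transacetalisation to methanol removes the three MOM groups under conditions mild enough that protonation of the trisubstituted prenyl alkene should remain slow.

Step 8
Reactants: 10 morachalcone A
Product: 11 4-[(1E)-3-[4-(acetyloxy)-2-hydroxy-3-(3-methylbut-2-en-1-yl)phenyl]-3-oxoprop-1-en-1-yl]benzene-1,3-diyl diacetate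
Conditions: Ac2O (3.1 equiv), pyridine, CH2Cl2, 0 °C
Reagents that add atoms: acetic anhydride, CC(=O)OC(C)=O
Why: Selective O-acylation should spare the 2'-OH, which is hydrogen-bonded to the ketone and flanked by the prenyl and acyl groups, and this leaves exactly one phenol free for boron in step 15.

Step 9
Reactants: 12 4-bromobenzene-1,3-diol (4-bromoresorcinol)
Product: 13 4-bromo-6-iodobenzene-1,3-diol
Conditions: NIS (1.0 equiv), TsOH·H2O (cat.), MeCN, 0 °C
Reagents that add atoms: N-iodosuccinimide, O=C1CCC(=O)N1I
Why: Electrophilic aromatic iodination under acidic conditions should go to C-6, para to one hydroxyl and ortho to the other, in preference to the hindered C-2 between the hydroxyls.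

Step 10
Reactants: 13 4-bromo-6-iodobenzene-1,3-diol; 14 1-ethynyl-3,5-dimethoxybenzene
Product: 16 5-bromo-2-(3,5-dimethoxyphenyl)-1-benzofuran-6-ol, via 4-bromo-6-[(3,5-dimethoxyphenyl)ethynyl]benzene-1,3-diol 15 (not isolated)
Conditions: PdCl2(PPh3)2 (cat.), CuI (cat.), Et3N, DMF, rt → 70 °C
Reagents that add atoms: none
Why: Sonogashira coupling is chemoselective for C–I over C–Br, and the resulting o-alkynylphenol should undergo Cu/Pd-promoted 5-endo-dig hydroalkoxylation through the only hydroxyl ortho to the alkyne, which closes the furan ring.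

Step 11
Reactants: 16 5-bromo-2-(3,5-dimethoxyphenyl)-1-benzofuran-6-ol
Product: 17 5-(5-bromo-6-hydroxy-1-benzofuran-2-yl)benzene-1,3-diol
Conditions: BBr3, CH2Cl2, −78 °C → rt; then H2O
Reagents that add atoms: none
Why: Lewis-acid cleavage of aryl methyl ethers (BBr3 demethylation) is compatible with the benzofuran and the aryl bromide and is done before any acid-sensitive diene is present.

Step 12
Reactants: 17 5-(5-bromo-6-hydroxy-1-benzofuran-2-yl)benzene-1,3-diol
Product: 18 5-[6-(acetyloxy)-5-bromo-1-benzofuran-2-yl]benzene-1,3-diyl diacetate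
Conditions: Ac2O, pyridine, DMAP (cat.), CH2Cl2, rt
Reagents that add atoms: acetic anhydride, CC(=O)OC(C)=O
Why: Exhaustive O-acylation masks all three phenols so that they cannot bind boron in step 15, and the ortho-acetoxy group also makes the bromide more reactive towards oxidative addition.

Step 13
Reactants: 19 2-methylbut-1-en-3-yne
Product: 20 4,4,5,5-tetramethyl-2-[(1E)-3-methylbuta-1,3-dien-1-yl]-1,3,2-dioxaborolane
Conditions: HBpin, Cp2Zr(H)Cl (cat.), Et3N (cat.), neat, 60 °C
Reagents that add atoms: pinacolborane, [H]B1OC(C)(C)C(C)(C)O1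
Why: Zirconium-catalysed syn, anti-Markovnikov hydroboration of the terminal alkyne should give the E-alkenylboronate and leave the 1,1-disubstituted alkene untouched.

Step 14
Reactants: 18 5-[6-(acetyloxy)-5-bromo-1-benzofuran-2-yl]benzene-1,3-diyl diacetate; 20 (E)-dienyl pinacol boronate
Product: 21 5-{6-(acetyloxy)-5-[(1E)-3-methylbuta-1,3-dien-1-yl]-1-benzofuran-2-yl}benzene-1,3-diyl diacetate
Conditions: Pd(OAc)2/SPhos (cat.), KF, THF–H2O (20:1), 40 °C
Reagents that add atoms: none
Why: Suzuki–Miyaura coupling with fluoride activation proceeds with retention of the E-alkene geometry, and the weakly basic fluoride conditions should spare the aryl acetates.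

Step 15
Reactants: 11 morachalcone A 4',2,4-triacetate; 21 diene triacetate
Product: 24 [(1R,2R,6S)-2-[6-(acetyloxy)-2-[3,5-bis(acetyloxy)phenyl]-1-benzofuran-5-yl]-6-[2,4-bis(acetyloxy)phenyl]-4-methylcyclohex-3-en-1-yl][4-(acetyloxy)-2-hydroxy-3-(3-methylbut-2-en-1-yl)phenyl]methanone, via (S)-VANOL borate chelate of 11 (six-membered O–B–O=C ring through the 2'-phenolate oxygen and the carbonyl oxygen) 22 (not isolated), via the corresponding (S)-VANOL borate chelate of the cycloadduct 23 (not isolated)
Conditions: (S)-VANOL (1.3 equiv), B(OPh)3 (1.3 equiv), THF, 60 °C, then vacuum; 11, then 21 (1.5 equiv), PhCF3, rt; aq. NaHCO3 work-up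
Reagents that add atoms: none
Why: Ligand exchange of the aryl borate with the only free phenol of 11 and coordination of the neighbouring carbonyl give the tetracoordinate six-membered chelate 22, which holds the enone s-cis, lowers its LUMO and blocks one π-face with the vaulted biaryl, and the diene 21 then adds in a concerted but asynchronous [4+2] cycloaddition in which its CH2 terminus bonds to the β-carbon (the leading bond) and its aryl-bearing terminus to the α-carbon. The closest known reaction type is the Diels–Alder reaction of 2'-hydroxychalcones with 1-aryl-3-methylbuta-1,3-dienes promoted by chiral boron complexes of biaryl diols. The cyclohexene is closed by an intermolecular suprafacial/suprafacial [4πs+2πs] cycloaddition, and work-up hydrolyses the product chelate 23 and returns the ligand. Of the three new stereocentres, the trans relation of the acyl and 2,4-diacetoxyphenyl groups is fixed by the E-enone geometry, the trans relation of the benzofuranyl and acyl groups by the exo orientation of the chelated carbonyl with respect to the E-diene, and the absolute configuration by the face of 22 that the (S)-ligand leaves open. The step needs regio-, exo- and facial selectivity: regiochemistry is secured by the match of the nucleophilic CH2 terminus of the aryl- and methyl-substituted diene with the boron-activated β-carbon, the exo mode should be favoured because the bulky borate under the chelate disfavours the endo placement of the diene backbone and its ortho-acetoxyaryl group, and activation is confined to the 2'-OH/C=O pair because every other phenol of both partners is acetylated.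

Step 16
Reactants: 24 hexaacetate cycloadduct
Product: 25 [(1R,2R,6S)-6-(2,4-dihydroxyphenyl)-2-[2-(3,5-dihydroxyphenyl)-6-hydroxy-1-benzofuran-5-yl]-4-methylcyclohex-3-en-1-yl][2,4-dihydroxy-3-(3-methylbut-2-en-1-yl)phenyl]methanone (CNP0150120.1)
Conditions: K2CO3 (cat.), degassed MeOH, 0 °C → rt, Ar; pH 6 buffer work-up
Reagents that add atoms: none
Why: Base-catalysed transesterification (methanolysis) removes the six aryl acetates without acid, so the prenyl group and ring alkene are not at risk, and the α-keto stereocentre is already in its all-equatorial, thermodynamically preferred configuration so enolisation should not erode it.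

**Compound list**

1 | 2,4-dihydroxyacetophenone | CC(=O)c1ccc(O)cc1O | starting material
2 | 3-chloro-3-methylbut-1-yne | C#CC(C)(C)Cl | starting material
3 | 1-[2-hydroxy-4-[(2-methylbut-3-yn-2-yl)oxy]phenyl]ethan-1-one | CC(=O)c1ccc(OC(C)(C)C#C)cc1O | intermediate
4 | 1-[2-hydroxy-4-[(2-methylbut-3-en-2-yl)oxy]phenyl]ethan-1-one | CC(=O)c1ccc(OC(C)(C)C=C)cc1O | intermediate
5 | 1-[2,4-dihydroxy-3-(3-methylbut-2-en-1-yl)phenyl]ethan-1-one | CC(=O)c1ccc(O)c(CC=C(C)C)c1O | intermediate
6 | 1-[2-hydroxy-4-(methoxymethoxy)-3-(3-methylbut-2-en-1-yl)phenyl]ethan-1-one | CC(=O)c1ccc(OCOC)c(CC=C(C)C)c1O | intermediate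
7 | 2,4-dihydroxybenzaldehyde | O=Cc1ccc(O)cc1O | starting material
8 | 2,4-bis(methoxymethoxy)benzaldehyde | COCOc1ccc(C=O)c(OCOC)c1 | intermediate
9 | (2E)-3-[2,4-bis(methoxymethoxy)phenyl]-1-[2-hydroxy-4-(methoxymethoxy)-3-(3-methylbut-2-en-1-yl)phenyl]prop-2-en-1-one | CC(C)=CCc1c(OCOC)ccc(C(=O)/C=C/c2ccc(OCOC)cc2OCOC)c1O | intermediate
10 | morachalcone A | CC(C)=CCc1c(O)ccc(C(=O)/C=C/c2ccc(O)cc2O)c1O | intermediate
11 | morachalcone A 4',2,4-triacetate (2'-OH free) | CC(C)=CCc1c(OC(C)=O)ccc(C(=O)/C=C/c2ccc(OC(C)=O)cc2OC(C)=O)c1O | intermediate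
12 | 4-bromobenzene-1,3-diol | Oc1ccc(Br)c(O)c1 | starting material
13 | 4-bromo-6-iodobenzene-1,3-diol | Oc1cc(O)c(I)cc1Br | intermediate
14 | 1-ethynyl-3,5-dimethoxybenzene | COc1cc(OC)cc(C#C)c1 | starting material
15 | 4-bromo-6-[(3,5-dimethoxyphenyl)ethynyl]benzene-1,3-diol | COc1cc(OC)cc(C#Cc2cc(Br)c(O)cc2O)c1 | intermediate
16 | 5-bromo-2-(3,5-dimethoxyphenyl)-1-benzofuran-6-ol | COc1cc(OC)cc(-c2cc3cc(Br)c(O)cc3o2)c1 | intermediate
17 | 5-(5-bromo-6-hydroxy-1-benzofuran-2-yl)benzene-1,3-diol | Oc1cc(O)cc(-c2cc3cc(Br)c(O)cc3o2)c1 | intermediate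
18 | 5-[6-(acetyloxy)-5-bromo-1-benzofuran-2-yl]benzene-1,3-diyl diacetate | CC(=O)Oc1cc(OC(C)=O)cc(-c2cc3cc(Br)c(OC(C)=O)cc3o2)c1 | intermediate
19 | 2-methylbut-1-en-3-yne | C=C(C)C#C | starting material
20 | 4,4,5,5-tetramethyl-2-[(1E)-3-methylbuta-1,3-dien-1-yl]-1,3,2-dioxaborolane | CC(=C)/C=C/B1OC(C)(C)C(C)(C)O1 | intermediate
21 | 5-{6-(acetyloxy)-5-[(1E)-3-methylbuta-1,3-dien-1-yl]-1-benzofuran-2-yl}benzene-1,3-diyl diacetate | CC(=C)/C=C/c1cc2cc(-c3cc(OC(C)=O)cc(OC(C)=O)c3)oc2cc1OC(C)=O | intermediate
22 | (S)-VANOL borate chelate of 11 (axial S configuration of the ligand is not expressed in the SMILES; configuration at boron not defined) | CC(C)=CCc1c(OC(C)=O)ccc2c1O[B-]1(Oc3c(c(-c4ccccc4)cc4ccccc34)-c3c(O1)c4ccccc4cc3-c3ccccc3)[O+]=C2/C=C/c1ccc(OC(C)=O)cc1OC(C)=O | intermediate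
23 | (S)-VANOL borate chelate of cycloadduct 24 (same remarks on ligand axis and boron) | CC(C)=CCc1c(OC(C)=O)ccc2c1O[B-]1(Oc3c(c(-c4ccccc4)cc4ccccc34)-c3c(O1)c4ccccc4cc3-c3ccccc3)[O+]=C2[C@@H]1[C@@H](c3ccc(OC(C)=O)cc3OC(C)=O)CC(C)=C[C@H]1c1cc3cc(-c4cc(OC(C)=O)cc(OC(C)=O)c4)oc3cc1OC(C)=O | intermediate
24 | (1R,2R,6S) hexaacetate cycloadduct (2'-OH free) | CC(C)=CCc1c(OC(C)=O)ccc(C(=O)[C@@H]2[C@@H](c3ccc(OC(C)=O)cc3OC(C)=O)CC(C)=C[C@H]2c2cc3cc(-c4cc(OC(C)=O)cc(OC(C)=O)c4)oc3cc2OC(C)=O)c1O | intermediate
25 | CNP0150120.1, (1R,2R,6S) all-trans adduct | CC(C)=CCc1c(O)ccc(C(=O)[C@@H]2[C@@H](c3ccc(O)cc3O)CC(C)=C[C@H]2c2cc3cc(-c4cc(O)cc(O)c4)oc3cc2O)c1O | target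

**Totals**

Total step count: 16. Longest linear sequence: 9 steps (steps 1, 2, 3, 4, 6, 7, 8, 15, 16).

**Steps most likely to fail, with fallbacks**

1. Step 15. The cycloaddition may show an insufficient preference for the exo mode, or insufficient facial discrimination by the borate, because the diene is large and either aryl group can stack against the chelate. Fallback: setting out from 11 and 21, the cycloaddition is run without a chiral promoter under electron-transfer catalysis by silica-supported silver nanoparticles (CH2Cl2, 50 °C), a known method for 2'-hydroxychalcones and aryl dienes in which both exo and endo adducts are expected. The endo diastereomer is removed on silica, and the racemic exo adduct, 24 together with its mirror image ent-24 F1, is resolved by preparative HPLC on a polysaccharide chiral stationary phase. The route is rejoined at 24.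

2. Step 7. Acidic removal of the MOM groups may be overtaken by cyclisation of the prenyl group onto a flanking phenol (chroman formation) or by acid-induced ring closure of the hydroxychalcone. Fallback: allyl ethers replace MOM ethers so that no acid is needed. Setting out from 5 and 7, allyl bromide/K2CO3 gives 1-[2-hydroxy-3-(3-methylbut-2-en-1-yl)-4-(prop-2-en-1-yloxy)phenyl]ethan-1-one F2 and 2,4-bis(prop-2-en-1-yloxy)benzaldehyde F3. Claisen–Schmidt condensation (KOH, EtOH) gives the tris(allyl) chalcone F4. Pd(PPh3)4-catalysed allyl transfer to morpholine (THF, rt) then releases the three phenols, and the route is rejoined at 10.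

3. Step 14. Aryl acetates may be lost to fluoride or hydroxide during transmetalation, and the dienyl boronate may protodeboronate or oligomerise before it couples. Fallback: setting out from 18, a Heck reaction with 2-methylbut-3-en-2-ol (Pd(OAc)2, P(o-tol)3, Et3N, DMF, 90 °C) gives the E-configured tertiary allylic alcohol 5-{6-(acetyloxy)-5-[(1E)-3-hydroxy-3-methylbut-1-en-1-yl]-1-benzofuran-2-yl}benzene-1,3-diyl diacetate F5. Dehydration with Burgess reagent (benzene, 50 °C) can eliminate only towards a methyl group and gives the diene, so the route is rejoined at 21.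

**Further compounds**

F1 | step 15 | ent-24, the (1S,2S,6R) hexaacetate that forms the racemate together with 24 | CC(C)=CCc1c(OC(C)=O)ccc(C(=O)[C@H]2[C@H](c3ccc(OC(C)=O)cc3OC(C)=O)CC(C)=C[C@@H]2c2cc3cc(-c4cc(OC(C)=O)cc(OC(C)=O)c4)oc3cc2OC(C)=O)c1O
F2 | step 7 | 1-[2-hydroxy-3-(3-methylbut-2-en-1-yl)-4-(prop-2-en-1-yloxy)phenyl]ethan-1-one | CC(=O)c1ccc(OCC=C)c(CC=C(C)C)c1O
F3 | step 7 | 2,4-bis(prop-2-en-1-yloxy)benzaldehyde | C=CCOc1ccc(C=O)c(OCC=C)c1
F4 | step 7 | (2E)-3-[2,4-bis(prop-2-en-1-yloxy)phenyl]-1-[2-hydroxy-3-(3-methylbut-2-en-1-yl)-4-(prop-2-en-1-yloxy)phenyl]prop-2-en-1-one | CC(C)=CCc1c(OCC=C)ccc(C(=O)/C=C/c2ccc(OCC=C)cc2OCC=C)c1O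
F5 | step 14 | 5-{6-(acetyloxy)-5-[(1E)-3-hydroxy-3-methylbut-1-en-1-yl]-1-benzofuran-2-yl}benzene-1,3-diyl diacetate | CC(C)(O)/C=C/c1cc2cc(-c3cc(OC(C)=O)cc(OC(C)=O)c3)oc2cc1OC(C)=O
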